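If free monomer decays like a first-order lag whose time constant shrinks in step with the initiator charged, the earlier runs can show it.

| setting | birch | cedar | Friday's | Sunday's |
|---|---|---|---|---|
| free monomer | 0.40 M | 0.40 M | 0.40 M | 0.40 M |
| initiator | 2 mM | 7 mM | 8.0 mM | 2.5 mM |
| remark | run made earlier | run made earlier |  |  |
| time |  |  | 10 min | 10 min |

| run | time / min | monomer in chains / % |
|---|---|---|
| birch | 0.833 | 1 |
| birch | 2.50 | 5 |
| birch | 5.00 | 12 |
| birch | 8.00 | 22 |
| cedar | 2.00 | 13 |
| cedar | 4.00 | 28 |
| cedar | 5.00 | 34 |
| cedar | 8.00 | 54 |

(standard deviation of a reading: 1.5 percentage points)

* which of the two ends with the longer chains by the average number of monomer units in a chain (chains begun, living or dead) ("neither" if they lie within 10%) (Friday's / Sunday's / neither)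
* average number of monomer units in a chain (chains begun, living or dead) at the end, Friday's
* average number of monomer units in a chain (chains begun, living or dead) at the end, Sunday's

- the average divides the monomer in chains by the number of chains begun, living and dead together
- the analysis behind the earlier runs scatters by 1.5 percentage points, standard deviation
- the earlier runs do not show the number of chains; that part of a forecast is a guess

Read the last rows of the two runs against each other, in logarithms. At 8.00 min birch has 22% in chains and cedar 54%. Taking what is not in chains as left, the natural logarithm of charge over left is 0.248 in birch and 0.777 in cedar. The second is 3.13 times the first for 3.50 times the initiator, and in powers of ten these two scattered readings give an order in initiator of 0.910. So I take the decay as pseudo-first-order, with a rate constant proportional to the initiator charged.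

Dividing by initiator and time gives 15.5 /M/min from birch and 13.9 /M/min from cedar. Their mean, 14.7 /M/min, is a reading of the fall of that logarithm per unit of initiator charged and of time; call it the grip.

One over grip times initiator is the time constant: 8.50 min for Friday's, 27.2 min for Sunday's. By my reckoning, at 10 min Friday's has 69.1% in chains and Sunday's 30.7%. That is 34.6 units per initiator charged in Friday's and 49.2 in Sunday's. These become lengths once divided by the share of initiator that begins a chain, which the readings do not show. If that share is equal in both flasks it cancels, so I commit to Sunday's being longer, by a factor of 1.42.

The forecast, working from a late slope and a lag, says Sunday's, with 34 (29 to 48) for Friday's and 50 (42 to 72) for Sunday's, and adds: “This assumes one chain per initiator, which is a guess.”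

Friday's ends at 144 and Sunday's at 199, so Sunday's is longer, by a factor of 1.38, from these steps:

    free monomer + initiator → spent initiator (k = 0.120 /M/s)
    free monomer + initiator → living end + monomer in chains (k = 0.0340 /M/s)
    free monomer + living end → monomer in chains + living end, rate k3*[living end]*[free monomer] (k = 1.00 /M/s)

At 10.0 min Friday's holds 0.00177 M of living end from 8.0 mM of initiator charged, a share of 22.1%. For Sunday's at 10 min, the grip reckons 69.3% of the free monomer charged still there, and the flask holds 72.0%. Read at 25 min, Sunday's has run 0.919 of the grip's time constants, so the grip reckons 39.9%, and the flask holds 43.8%.

All runs were generated by integration on assumed constants, noise included.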